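**Plan**

- Locants: ring A is the arene; ring B is the tetralin cyclohexane with C1 (benzylic CH), C2 (lactone α-carbon), C3 (quaternary, methyl-bearing) and C4 (CMe2); ring C is the cycloheptenone bridging C1 and C3; ring D is the γ-lactone from the C2 carboxyl to the bridge carbinol carbon.
- Retrosynthesis cuts, in order: the enone C=C and both C–Br bonds; then the lactone C–O bond and the acyloin C–C bond of ring C, back to a dialdehyde whose two formyl carbons are CO units; last the C2–C3 bond of ring B.
- Enabling feature: C3 is a quaternary stereocentre that carries a vinylic carbon of ring C and is bonded to C2, the α-carbon of the lactone carbonyl. This is the pattern left when a β-keto ester carbanion attacks the substituted terminus of a π-allyl.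
- Forward: ring A is bought as a tetralone, whose carbocycle is opened to an aryl β-keto ester with an ortho allylic carbonate. Ring B closes in the asymmetric Tsuji–Trost step, rings C and D close together in a benzoin/lactonisation cascade, and bromination and dehydrogenation finish.
- Stereochemistry: the chiral ligand on palladium sets C3. C1, C2 and the carbinol carbon are epimerisable or formed reversibly and are locked relative to C3 by the two bridging ring closures.

Key step: step 9

Remark: 7-bromo-4,4-dimethyl-1-tetralone is taken as a catalogue compound, and both bromines are introduced late because an acyl group on ring A would misdirect bromination and aryl bromides would compete for zerovalent palladium in the key step.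

**Route**

Step 1
Reactants: 1 7-bromo-4,4-dimethyl-3,4-dihydronaphthalen-1(2H)-one; 2 ethylboronic acid
Product: 3 7-ethyl-4,4-dimethyl-3,4-dihydronaphthalen-1(2H)-one
Conditions: PdCl2(dppf) (5 mol%), K2CO3, toluene/H2O, 90 °C
Reagents that add atoms: none
Why: Suzuki–Miyaura coupling of an unhindered, ketone-activated aryl bromide with ethylboronic acid is routine with a dppf-ligated palladium catalyst, whose wide bite angle favours reductive elimination over β-hydride elimination.

Step 2
Reactants: 3 7-ethyl-4,4-dimethyl-3,4-dihydronaphthalen-1(2H)-one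
Product: 4 7-ethyl-4,4-dimethylnaphthalen-1(4H)-one
Conditions: IBX, DMSO, 70 °C
Reagents that add atoms: none
Why: IBX dehydrogenation of the aryl ketone through its enol should stop at the 4H-naphthalenone because the gem-dimethyl carbon blocks aromatisation.

Step 3
Reactants: 4 7-ethyl-4,4-dimethylnaphthalen-1(4H)-one
Product: 6 7-ethyl-3,4,4-trimethylnaphthalen-1(4H)-one, via trimethylsilyl enol ether 5 (not isolated)
Conditions: MeMgBr, CuBr·SMe2 (10 mol%), TMSCl, THF, −40 °C; then Pd(OAc)2 (1.1 equiv), MeCN, rt
Reagents that add atoms: methylmagnesium bromide, C[Mg]Br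
Why: Copper-catalysed, TMSCl-accelerated conjugate addition of the methyl Grignard reagent should place the methyl group at C3 despite the neighbouring quaternary carbon, and Saegusa–Ito oxidation of the silyl enol ether by divalent palladium restores the C2=C3 double bond, so the transient C3 stereocentre is erased.

Step 4
Reactants: 6 7-ethyl-3,4,4-trimethylnaphthalen-1(4H)-one
Product: 7 5-ethyl-2-(2-methyl-3-oxobutan-2-yl)benzoic acid
Conditions: O3, CH2Cl2/MeOH, −78 °C; then H2O2, aq. NaOH, 0 °C to rt; then HCl
Reagents that add atoms: ozone, [O-][O+]=O; hydrogen peroxide, OO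
Why: Ozonolysis of the enone C2=C3 bond with alkaline peroxide work-up should leave C3 as the methyl ketone and degrade the aryl glyoxal fragment to the benzoic acid with loss of C2, the carboxylate being inert to the intramolecular Claisen condensation that an ester would suffer.

Step 5
Reactants: 7 5-ethyl-2-(2-methyl-3-oxobutan-2-yl)benzoic acid; 8 triethyl phosphonoacetate
Product: 9 2-[(3E)-5-ethoxy-2,3-dimethyl-5-oxopent-3-en-2-yl]-5-ethylbenzoic acid
Conditions: NaH (4 equiv), DME, 0 to 85 °C; then HCl
Reagents that add atoms: none
Why: Horner–Wadsworth–Emmons olefination of the methyl ketone, run on the sodium carboxylate so that no acyl electrophile is present, should favour the E enoate because the tertiary alkyl group and the ester avoid each other, and any Z isomer is removed here.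

Step 6
Reactants: 9 2-[(3E)-5-ethoxy-2,3-dimethyl-5-oxopent-3-en-2-yl]-5-ethylbenzoic acid
Product: 10 5-ethyl-2-[(3E)-5-hydroxy-2,3-dimethylpent-3-en-2-yl]benzoic acid
Conditions: i-Bu2AlH (4 equiv), CH2Cl2, −78 °C; aq. potassium sodium tartrate
Reagents that add atoms: none
Why: i-Bu2AlH reduces the conjugated ethyl ester by 1,2-addition to the allylic alcohol at −78 °C, while the hindered aluminium benzoate formed from the acid should not be reduced at that temperature.

Step 7
Reactants: 10 5-ethyl-2-[(3E)-5-hydroxy-2,3-dimethylpent-3-en-2-yl]benzoic acid; 11 methyl chloroformate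
Product: 13 5-ethyl-2-[(3E)-5-[(methoxycarbonyl)oxy]-2,3-dimethylpent-3-en-2-yl]benzoic acid, via mixed carbonic anhydride 12 (not isolated)
Conditions: pyridine, CH2Cl2, 0 °C (2.5 equiv of 11); then H2O, rt
Reagents that add atoms: none
Why: Pyridine-mediated acylation of the primary allylic alcohol by the chloroformate gives the carbonate, and the mixed anhydride formed at the hindered carboxyl group is hydrolysed back to the acid on aqueous quench.

Step 8
Reactants: 13 5-ethyl-2-[(3E)-5-[(methoxycarbonyl)oxy]-2,3-dimethylpent-3-en-2-yl]benzoic acid; 14 potassium methyl malonate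
Product: 16 methyl 3-{5-ethyl-2-[(3E)-5-[(methoxycarbonyl)oxy]-2,3-dimethylpent-3-en-2-yl]phenyl}-3-oxopropanoate, via acyl imidazolide 15 (not isolated)
Conditions: CDI, THF, rt; then MgCl2, Et3N, MeCN, rt to 40 °C; aq. HCl
Reagents that add atoms: none
Why: Masamune–Brooks homologation (acyl imidazolide, C-acylation of the magnesium malonate, decarboxylation) builds the β-keto ester under near-neutral conditions that leave the allylic carbonate untouched.

Step 9
Reactants: 16 methyl 3-{5-ethyl-2-[(3E)-5-[(methoxycarbonyl)oxy]-2,3-dimethylpent-3-en-2-yl]phenyl}-3-oxopropanoate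
Product: 17 methyl (2S,3R)-3-ethenyl-7-ethyl-3,4,4-trimethyl-1-oxo-1,2,3,4-tetrahydronaphthalene-2-carboxylate
Conditions: Pd2(dba)3·CHCl3 (2.5 mol%), (1R,2R)-N,N'-bis[2-(diphenylphosphino)benzoyl]cyclohexane-1,2-diamine (7.5 mol%; its antipode if a test run shows the opposite sense), degassed CH2Cl2, rt
Reagents that add atoms: none
Why: Zerovalent palladium ionises the allylic carbonate with loss of CO2, and the methoxide released deprotonates the β-keto ester, so electrophile and nucleophile arise together without added base. The 1,1-disubstituted η3-allyl complex should exchange its two faces by η3–η1–η3 isomerisation through the unsubstituted CH2 terminus faster than it is trapped, so both ionisation modes of the achiral carbonate funnel into the diastereomeric complex that the chiral diphosphine pocket lets react; the closest known reaction type is the asymmetric intramolecular Tsuji–Trost alkylation of β-keto esters, together with ligand-controlled ring-forming attack at the more substituted allyl terminus. The enolate carbon attacks anti to palladium at the fully substituted terminus in a 6-exo closure that forms ring B, whereas attack at the CH2 terminus would need an eight-membered ring and O-alkylation gives an allyl enol ether that can re-ionise and is therefore no dead end. The quaternary stereocentre C3 is set by the ligand, while C2 lies between two carbonyl groups, equilibrates and is erased in step 10 (it is drawn cis to the vinyl group). The step needs regioselectivity for the hindered terminus, secured by ring size and by both partners being held ortho on ring A, and enantioselectivity, secured by the ligand acting on the equilibrating allyl complex; the E carbonate is used geometrically pure because syn and anti allyl isomers need not converge.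

Step 10
Reactants: 17 methyl (2S,3R)-3-ethenyl-7-ethyl-3,4,4-trimethyl-1-oxo-1,2,3,4-tetrahydronaphthalene-2-carboxylate
Product: 18 methyl (3S)-3-ethenyl-7-ethyl-3,4,4-trimethyl-1-{[(trifluoromethyl)sulfonyl]oxy}-3,4-dihydronaphthalene-2-carboxylate
Conditions: NaH, THF, 0 °C; then Tf2O, −78 to 0 °C
Reagents that add atoms: trifluoromethanesulfonic anhydride, O=S(=O)(OS(=O)(=O)C(F)(F)F)C(F)(F)F
Why: O-sulfonylation of the sodium enolate of the β-keto ester gives the enol triflate, which activates C1 for carbon–carbon bond formation; C3 is untouched and its descriptor changes only through the priority rules.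

Step 11
Reactants: 18 methyl (3S)-3-ethenyl-7-ethyl-3,4,4-trimethyl-1-{[(trifluoromethyl)sulfonyl]oxy}-3,4-dihydronaphthalene-2-carboxylate
Product: 19 methyl (3S)-3-ethenyl-7-ethyl-1-formyl-3,4,4-trimethyl-3,4-dihydronaphthalene-2-carboxylate
Conditions: Pd(OAc)2 (5 mol%), dppp (5 mol%), CO (1 atm), Et3SiH, Et3N, DMF, 70 °C
Reagents that add atoms: carbon monoxide, [C-]#[O+]
Why: Palladium-catalysed reductive carbonylation (formylation) of the electron-poor enol triflate with CO and a silane installs the one-carbon aldehyde at C1, and cyclisation of the acylpalladium onto the vinyl group is excluded because it would create a bridgehead alkene.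

Step 12
Reactants: 19 methyl (3S)-3-ethenyl-7-ethyl-1-formyl-3,4,4-trimethyl-3,4-dihydronaphthalene-2-carboxylate
Product: 20 methyl (1S,2R,3R)-3-ethenyl-7-ethyl-1-formyl-3,4,4-trimethyl-1,2,3,4-tetrahydronaphthalene-2-carboxylate
Conditions: Zn dust, AcOH, rt
Reagents that add atoms: none
Why: Dissolving-metal reduction of the ene-1,4-dicarbonyl unit by zinc in acetic acid should saturate only the electron-poor tetrasubstituted double bond and spare the vinyl group; C1 and C2 are expected as an epimeric mixture, but both are α to a carbonyl and are corrected in step 14 (the required isomer is the one listed).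

Step 13
Reactants: 20 methyl (1S,2R,3R)-3-ethenyl-7-ethyl-1-formyl-3,4,4-trimethyl-1,2,3,4-tetrahydronaphthalene-2-carboxylate
Product: 21 methyl (1S,2R,3R)-7-ethyl-1-formyl-3,4,4-trimethyl-3-(3-oxopropyl)-1,2,3,4-tetrahydronaphthalene-2-carboxylate
Conditions: Rh(acac)(CO)2 (2 mol%), tris(2,4-di-tert-butylphenyl) phosphite (8 mol%), CO/H2 (1:1, 20 bar), toluene, 80 °C
Reagents that add atoms: carbon monoxide, [C-]#[O+]
Why: Rhodium-catalysed hydroformylation of a vinyl group on a quaternary carbon can only give the linear aldehyde and cannot isomerise, since there is no allylic hydrogen.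

Step 14
Reactants: 21 methyl (1S,2R,3R)-7-ethyl-1-formyl-3,4,4-trimethyl-3-(3-oxopropyl)-1,2,3,4-tetrahydronaphthalene-2-carboxylate
Product: 23 didebromo-dihydrosalimabromide, that is (1S,2R,3R)-7-ethyl-3,4,4-trimethyltetralin bridged from C1 to C3 by –CH(O–)–C(=O)–CH2–CH2– (carbinol carbon on C1, S) whose carbinol oxygen is acylated by the C2 carboxyl as a γ-lactone, via hydroxy ketone ester 22 (not isolated)
Conditions: 2-(pentafluorophenyl)-6,7-dihydro-5H-pyrrolo[2,1-c][1,2,4]triazol-2-ium tetrafluoroborate (20 mol%), DBU (0.3 equiv), THF, 40 °C; then NaOMe (cat.), MeOH, rt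
Reagents that add atoms: none
Why: In this carbene-catalysed intramolecular cross-benzoin reaction the carbene should add to the unhindered aliphatic aldehyde, the Breslow intermediate attacks the branched aldehyde once base has epimerised C1 into the 1,3-cis arrangement, and methoxide-mediated epimerisation at C2 lets the new hydroxyl close the γ-lactone, which drains the reversible benzoin equilibrium and so fixes C1, C2 and the carbinol carbon relative to C3.

Step 15
Reactants: 23 didebromo-dihydrosalimabromide
Product: 24 dihydrosalimabromide, the 6,8-dibromo derivative of 23 with the same (1S,2R,3R, carbinol S) configuration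
Conditions: Br2 (2.2 equiv), AgO2CCF3 (2.2 equiv), TFA, 0 °C
Reagents that add atoms: bromine, BrBr
Why: Electrophilic aromatic bromination by the trifluoroacetyl hypobromite formed from Br2 and AgO2CCF3 should take the two positions ortho to the ethyl group, each also ortho or para to the ring carbon bearing C1, while the remaining position is activated by one alkyl group only and is shielded by the gem-dimethyl carbon; the cold, bromide-free medium disfavours α-bromination of the ketone.

Step 16
Reactants: 24 dihydrosalimabromide
Product: 25 salimabromide, that is 24 with a cis C=C in place of the bridge CH2–CH2 (enone conjugated to the bridge ketone), (1S,2R,3R, carbinol S)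
Conditions: IBX, DMSO, 70 °C
Reagents that add atoms: none
Why: IBX dehydrogenation of the cycloheptanone can only proceed toward the CH2–CH2 side because the other α-carbon is a bridgehead that cannot enolise, which should give the enone without touching any stereocentre.

**Compound list**

1 | 7-bromo-4,4-dimethyl-3,4-dihydronaphthalen-1(2H)-one | O=C1CCC(C)(C)c2ccc(Br)cc12 | starting material
2 | ethylboronic acid | CCB(O)O | starting material
3 | 7-ethyl-4,4-dimethyl-3,4-dihydronaphthalen-1(2H)-one | CCc1ccc2c(c1)C(=O)CCC2(C)C | intermediate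
4 | 7-ethyl-4,4-dimethylnaphthalen-1(4H)-one | CCc1ccc2c(c1)C(=O)C=CC2(C)C | intermediate
5 | [(7-ethyl-3,4,4-trimethyl-3,4-dihydronaphthalen-1-yl)oxy]trimethylsilane (racemic) | CCc1ccc2c(c1)C(O[Si](C)(C)C)=CC(C)C2(C)C | intermediate
6 | 7-ethyl-3,4,4-trimethylnaphthalen-1(4H)-one | CCc1ccc2c(c1)C(=O)C=C(C)C2(C)C | intermediate
7 | 5-ethyl-2-(2-methyl-3-oxobutan-2-yl)benzoic acid | CCc1ccc(C(C)(C)C(C)=O)c(c1)C(=O)O | intermediate
8 | triethyl phosphonoacetate | CCOC(=O)CP(=O)(OCC)OCC | starting material
9 | 2-[(3E)-5-ethoxy-2,3-dimethyl-5-oxopent-3-en-2-yl]-5-ethylbenzoic acid | CCOC(=O)/C=C(C)/C(C)(C)c1ccc(CC)cc1C(=O)O | intermediate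
10 | 5-ethyl-2-[(3E)-5-hydroxy-2,3-dimethylpent-3-en-2-yl]benzoic acid | OC/C=C(C)/C(C)(C)c1ccc(CC)cc1C(=O)O | intermediate
11 | methyl chloroformate | COC(=O)Cl | starting material
12 | 5-ethyl-2-[(3E)-5-[(methoxycarbonyl)oxy]-2,3-dimethylpent-3-en-2-yl]benzoic methyl carbonic anhydride | COC(=O)OC/C=C(C)/C(C)(C)c1ccc(CC)cc1C(=O)OC(=O)OC | intermediate
13 | 5-ethyl-2-[(3E)-5-[(methoxycarbonyl)oxy]-2,3-dimethylpent-3-en-2-yl]benzoic acid | COC(=O)OC/C=C(C)/C(C)(C)c1ccc(CC)cc1C(=O)O | intermediate
14 | potassium methyl malonate | COC(=O)CC(=O)[O-].[K+] | starting material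
15 | 1-{5-ethyl-2-[(3E)-5-[(methoxycarbonyl)oxy]-2,3-dimethylpent-3-en-2-yl]benzoyl}-1H-imidazole | COC(=O)OC/C=C(C)/C(C)(C)c1ccc(CC)cc1C(=O)n1ccnc1 | intermediate
16 | methyl 3-{5-ethyl-2-[(3E)-5-[(methoxycarbonyl)oxy]-2,3-dimethylpent-3-en-2-yl]phenyl}-3-oxopropanoate | CCc1ccc(C(C)(C)/C(C)=C/COC(=O)OC)c(c1)C(=O)CC(=O)OC | intermediate
17 | methyl (2S,3R)-3-ethenyl-7-ethyl-3,4,4-trimethyl-1-oxo-1,2,3,4-tetrahydronaphthalene-2-carboxylate | CCc1ccc2c(c1)C(=O)[C@@H](C(=O)OC)[C@@](C)(C=C)C2(C)C | intermediate
18 | methyl (3S)-3-ethenyl-7-ethyl-3,4,4-trimethyl-1-{[(trifluoromethyl)sulfonyl]oxy}-3,4-dihydronaphthalene-2-carboxylate | CCc1ccc2c(c1)C(OS(=O)(=O)C(F)(F)F)=C(C(=O)OC)[C@@](C)(C=C)C2(C)C | intermediate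
19 | methyl (3S)-3-ethenyl-7-ethyl-1-formyl-3,4,4-trimethyl-3,4-dihydronaphthalene-2-carboxylate | CCc1ccc2c(c1)C(C=O)=C(C(=O)OC)[C@@](C)(C=C)C2(C)C | intermediate
20 | methyl (1S,2R,3R)-3-ethenyl-7-ethyl-1-formyl-3,4,4-trimethyl-1,2,3,4-tetrahydronaphthalene-2-carboxylate | CCc1ccc2c(c1)[C@@H](C=O)[C@@H](C(=O)OC)[C@@](C)(C=C)C2(C)C | intermediate
21 | methyl (1S,2R,3R)-7-ethyl-1-formyl-3,4,4-trimethyl-3-(3-oxopropyl)-1,2,3,4-tetrahydronaphthalene-2-carboxylate | CCc1ccc2c(c1)[C@@H](C=O)[C@@H](C(=O)OC)[C@@](C)(CCC=O)C2(C)C | intermediate
22 | methyl (1S,2R,3R)-7-ethyl-3,4,4-trimethyltetralin-2-carboxylate bridged from C1 to C3 by –CH(OH)–C(=O)–CH2–CH2– (carbinol carbon on C1, S) | CCc1ccc2c(c1)[C@H]3[C@H](O)C(=O)CC[C@](C)([C@@H]3C(=O)OC)C2(C)C | intermediate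
23 | didebromo-dihydrosalimabromide (saturated keto γ-lactone without bromine; 1S,2R,3R, carbinol S) | CCc1ccc2c(c1)[C@H]1[C@@H]3OC(=O)[C@H]1[C@@](C)(CCC3=O)C2(C)C | intermediate
24 | dihydrosalimabromide (6,8-dibromo derivative of 23) | CCc1c(Br)cc2c(c1Br)[C@H]1[C@@H]3OC(=O)[C@H]1[C@@](C)(CCC3=O)C2(C)C | intermediate
25 | salimabromide | CCc1c(Br)cc2c(c1Br)[C@H]1[C@@H]3OC(=O)[C@H]1[C@@](C)(C=CC3=O)C2(C)C | target

**Step count and risks**

Total: 16 steps. Longest linear sequence: 16 steps (1 to 25).

Steps most likely to fail:

Step 9. Capture of the crowded allyl terminus, which is flanked by the gem-dimethyl carbon, may be slower than β-hydride loss from the allyl methyl group to a 1,3-diene, or the ligand may discriminate the allyl faces poorly. The fallback forms the same bond without a metal and sets out from 16. Methanolysis of the carbonate (K2CO3, MeOH, 0 °C) would give methyl 3-{5-ethyl-2-[(3E)-5-hydroxy-2,3-dimethylpent-3-en-2-yl]phenyl}-3-oxopropanoate F1. Mesylation and chloride exchange (MsCl, Et3N, then LiCl, THF) would give methyl 3-{2-[(3E)-5-chloro-2,3-dimethylpent-3-en-2-yl]-5-ethylphenyl}-3-oxopropanoate F2. Intramolecular SN2' C-alkylation of the β-keto ester under solid–liquid phase transfer (K2CO3, N-(9-anthracenylmethyl)cinchonidinium or -cinchoninium chloride, whichever leads to the 3R series, in toluene) should close the six-membered ring at the γ-carbon, since direct displacement would need an eight-membered ring, and returns to 17; if the enantiomeric purity is insufficient, 17 would be resolved.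

Step 14. The enolisable aliphatic aldehyde may undergo intramolecular aldol condensation to a six-membered ring, or intermolecular acyloin oligomerisation, faster than the seven-membered closure. The fallback replaces the base-mediated umpolung by a reductive radical coupling and sets out from 21. SmI2 (THF, t-BuOH, −78 °C) should give, by pinacol coupling through an ester-chelated ketyl, the cis-diol methyl (1S,2R,3R)-7-ethyl-3,4,4-trimethyltetralin-2-carboxylate bridged by –CH(OH)–CH(OH)–CH2–CH2– F3. Lactonisation (K2CO3, MeOH) would give the hydroxy lactone, the C21 alcohol of 23, F4. Dess–Martin oxidation of the remaining secondary alcohol returns to 23.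

Step 5. The phosphonate anion may fail to add to the tert-alkyl methyl ketone of the carboxylate salt, through steric shielding and charge repulsion, and return starting material. The fallback uses a small acetylide and sets out from 7. Lithium ethoxyacetylide (3 equiv, THF, −78 °C) should give 2-(5-ethoxy-3-hydroxy-2,3-dimethylpent-4-yn-2-yl)-5-ethylbenzoic acid F5. Meyer–Schuster rearrangement (Sc(OTf)3 cat., EtOH, rt) converts it into the enoate and returns to 9 after removal of any Z isomer.

Further compounds
F1 | step 9 | methyl 3-{5-ethyl-2-[(3E)-5-hydroxy-2,3-dimethylpent-3-en-2-yl]phenyl}-3-oxopropanoate | CCc1ccc(C(C)(C)/C(C)=C/CO)c(c1)C(=O)CC(=O)OC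
F2 | step 9 | methyl 3-{2-[(3E)-5-chloro-2,3-dimethylpent-3-en-2-yl]-5-ethylphenyl}-3-oxopropanoate | CCc1ccc(C(C)(C)/C(C)=C/CCl)c(c1)C(=O)CC(=O)OC
F3 | step 14 | methyl (1S,2R,3R)-7-ethyl-3,4,4-trimethyltetralin-2-carboxylate bridged from C1 to C3 by –CH(OH)–CH(OH)–CH2–CH2– (cis-diol) | CCc1ccc2c(c1)[C@H]3[C@H](O)[C@H](O)CC[C@](C)([C@@H]3C(=O)OC)C2(C)C
F4 | step 14 | hydroxy lactone, the secondary alcohol corresponding to the bridge ketone of 23 | CCc1ccc2c(c1)[C@H]1[C@@H]3OC(=O)[C@H]1[C@@](C)(CC[C@H]3O)C2(C)C
F5 | step 5 | 2-(5-ethoxy-3-hydroxy-2,3-dimethylpent-4-yn-2-yl)-5-ethylbenzoic acid (racemic) | CCOC#CC(C)(O)C(C)(C)c1ccc(CC)cc1C(=O)O
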